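**Retrosynthetic overview**
1. Target 19 ⇐ bis(benzyl ether) 18 (hydrogenolysis) ⇐ 4-carboxy lactone 16 (radical removal of a carboxyl group on C4 that is not in the target).
2. Key disconnection: the C3–C4 bond (made together with O2–C1) of lactone ring B; 16 ⇐ homophthalic anhydride 14 + aldehyde 8 by a catalytic asymmetric formal [4+2] (Tamura-type) annulation that also sets C3 (R).
3. Enabling feature: C4 is benzylic and sits on C4a, next to C8a, which carries the C1 carboxyl; one extra carbonyl carbon between C4 and the C1 carboxyl oxygen closes a six-membered anhydride ring on ring A, which makes C4–H acidic and holds C1 as an acyl donor for the oxygen that arrives with C3.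
4. 14 ⇐ methyl orsellinate 9 (O-benzylation, lateral carboxylation of the ring methyl group, hydrolysis, cyclodehydration); 8 ⇐ (S)-propylene oxide 2 + the C9 Grignard reagent from 1 (fixes the remote S centre), then O-methylation, hydroboration, oxidation.
5. Order of rings: ring A is bought; the temporary anhydride ring is closed in step 8 and exchanged for lactone ring B in step 9.

Key step: step 9

Assumption: the facial preference of the squaramide catalyst is taken to follow the known homophthalic anhydride/aldehyde cases; of the two pseudo-enantiomeric catalysts (quinine- or quinidine-derived) the one that delivers 3R is used, and the route is written for it.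

**Step 1**
Reactants: 1 9-bromonon-1-ene; 2 (S)-2-methyloxirane
Product: 4 (S)-dodec-11-en-2-ol, via non-8-en-1-ylmagnesium bromide 3 (not isolated)
Conditions: Mg, THF, rt → 40 °C; then 2, CuI (5 mol %), THF, −30 → 0 °C; H2O work-up
Reagents that add atoms: none
Why: Copper-catalysed Grignard opening of a terminal epoxide is an SN2 attack at the unsubstituted carbon, so the C–O stereocentre of 2 is not touched and 4 should form as the (S)-alcohol.

**Step 2**
Reactants: 4 (S)-dodec-11-en-2-ol
Product: 5 (S)-11-methoxydodec-1-ene
Conditions: NaH, MeI, THF, 0 °C → rt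
Reagents that add atoms: iodomethane, CI
Why: Williamson ether synthesis on the sodium alkoxide methylates oxygen only, so the (S) centre is retained.

**Step 3**
Reactants: 5 (S)-11-methoxydodec-1-ene
Product: 7 (S)-11-methoxydodecan-1-ol, via B-alkyl-9-BBN adduct 6 (not isolated)
Conditions: 9-BBN, THF, 0 °C → rt; then NaOH (aq.), H2O2, 0 °C → rt
Reagents that add atoms: hydrogen peroxide, OO
Why: Brown hydroboration with the bulky 9-BBN places boron on the terminal carbon (anti-Markovnikov) and alkaline peroxide oxidation replaces boron by hydroxyl without affecting the remote methyl ether.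

**Step 4**
Reactants: 7 (S)-11-methoxydodecan-1-ol
Product: 8 (S)-11-methoxydodecanal
Conditions: PhI(OAc)2, (2,2,6,6-tetramethylpiperidin-1-yl)oxyl (TEMPO, 10 mol %), CH2Cl2, rt
Reagents that add atoms: none
Why: The oxoammonium (TEMPO) oxidation with PhI(OAc)2 as terminal oxidant converts a primary alcohol to the aldehyde and should not over-oxidise in the absence of water.

**Step 5**
Reactants: 9 methyl 2,4-dihydroxy-6-methylbenzoate
Product: 10 methyl 2,4-bis(benzyloxy)-6-methylbenzoate
Conditions: BnBr (2.5 equiv), K2CO3, DMF, 60 °C
Reagents that add atoms: benzyl bromide, BrCc1ccccc1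
Why: Williamson O-alkylation of both phenoxides proceeds in a polar aprotic solvent, the hydrogen-bonded 2-hydroxyl needing the excess reagent and heat.

**Step 6**
Reactants: 10 methyl 2,4-bis(benzyloxy)-6-methylbenzoate
Product: 12 [3,5-bis(benzyloxy)-2-(methoxycarbonyl)phenyl]acetic acid, via benzylic lithium 11 (not isolated)
Conditions: LiN(iPr)2 (LDA, 2.2 equiv), THF, −78 °C; then CO2 (g), −78 °C → rt; 1 M HCl work-up
Reagents that add atoms: carbon dioxide, O=C=O
Why: Lateral (benzylic) lithiation of an ortho-toluate is favoured because the anion is conjugated with the ortho ester carbonyl, and the benzylic organolithium is carboxylated by CO2 faster than it attacks the shielded ester.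

**Step 7**
Reactants: 12 [3,5-bis(benzyloxy)-2-(methoxycarbonyl)phenyl]acetic acid
Product: 13 2,4-bis(benzyloxy)-6-(carboxymethyl)benzoic acid
Conditions: KOH, EtOH–H2O, reflux; then HCl (aq.)
Reagents that add atoms: potassium hydroxide, [K+].[OH-]
Why: Saponification of the methyl ester (forcing conditions because of the two ortho substituents) gives the homophthalic acid, the aryl benzyl ethers being inert to hydroxide.

**Step 8**
Reactants: 13 2,4-bis(benzyloxy)-6-(carboxymethyl)benzoic acid
Product: 14 6,8-bis(benzyloxy)isochromane-1,3-dione
Conditions: Ac2O, toluene, 110 °C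
Reagents that add atoms: none
Why: Cyclodehydration of the 1,5-diacid with acetic anhydride closes the six-membered homophthalic anhydride ring, which is favoured over intermolecular anhydride formation.

**Step 9**
Reactants: 14 6,8-bis(benzyloxy)isochromane-1,3-dione; 8 (S)-11-methoxydodecanal
Product: 16 (3R,4S)-6,8-bis(benzyloxy)-3-[(10S)-10-methoxyundecyl]-1-oxoisochromane-4-carboxylic acid (3,4-trans), via aldol adduct 15 (not isolated)
Conditions: 9-amino-9-deoxy-epi-cinchona squaramide catalyst (N′-[3,5-bis(trifluoromethyl)phenyl], pseudo-enantiomer as assumed above, 5 mol %), MTBE, −15 °C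
Reagents that add atoms: none
Why: The quinuclidine nitrogen of the bifunctional catalyst enolises anhydride 14 at C4 while the squaramide N–H bonds bind and orient aldehyde 8; the C4 enolate adds to the aldehyde carbon (C3–C4 bond, adduct 15) and the new alkoxide then attacks the aryl-bound anhydride carbonyl C1, so that the anhydride ring opens as lactone ring B closes and the bridging carbonyl carbon is left as the C4 carboxylic acid. The closest known reaction type is the cinchona-squaramide-catalysed formal [4+2] (Tamura-type) cycloaddition of homophthalic anhydride with aldehydes to 1-oxoisochromane-4-carboxylic acids. Ring B closes as a formal [4+2], the C3–C4 bond forming in the aldol event and the O2–C1 bond by 6-exo-trig acyl transfer, whereas attack on the other anhydride carbonyl would give a four-membered ring and is excluded by strain. C3 is set by the catalyst through the face of the hydrogen-bonded aldehyde that is presented to the enolate, C4 is set relative to C3 (trans expected) but is erased in step 10 so that any 4-epimer is carried along, and the remote C10′ centre is too far away to interfere. The step needs chemoselectivity for enolisation of the anhydride over self-aldol of the enolisable aldehyde, which the much higher C–H acidity of 14 (benzylic and α to an anhydride carbonyl) should secure at low temperature with only a catalytic amount of a tertiary amine base.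

**Step 10**
Reactants: 16 (3R,4S)-6,8-bis(benzyloxy)-3-[(10S)-10-methoxyundecyl]-1-oxoisochromane-4-carboxylic acid
Product: 18 (3R)-6,8-bis(benzyloxy)-3-[(10S)-10-methoxyundecyl]isochroman-1-one, via thiohydroxamate ester 17 (not isolated)
Conditions: N-hydroxypyridine-2-thione, DCC, CH2Cl2, 0 °C → rt, dark; then t-BuSH (excess), hν (visible lamp), rt
Reagents that add atoms: none
Why: Barton reductive decarboxylation fragments the thiohydroxamate ester under light to CO2 and the benzylic C4 radical, which takes a hydrogen atom from the thiol, and C3 is not involved so its configuration is kept.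

**Step 11**
Reactants: 18 (3R)-6,8-bis(benzyloxy)-3-[(10S)-10-methoxyundecyl]isochroman-1-one
Product: 19 (3R)-6,8-dihydroxy-3-[(10S)-10-methoxyundecyl]isochroman-1-one
Conditions: H2 (1 atm), Pd/C, EtOAc–MeOH, rt
Reagents that add atoms: none
Why: Catalytic hydrogenolysis cleaves the two aryl benzyl ethers, while the lactone, whose C3–O bond is not benzylic, and the alkyl methyl ether are stable.

**Compound list**
1 | 9-bromonon-1-ene | C=CCCCCCCCBr | starting material
2 | (S)-2-methyloxirane | C[C@H]1CO1 | starting material
3 | non-8-en-1-ylmagnesium bromide | C=CCCCCCCC[Mg]Br | intermediate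
4 | (S)-dodec-11-en-2-ol | C[C@H](O)CCCCCCCCC=C | intermediate
5 | (S)-11-methoxydodec-1-ene | CO[C@@H](C)CCCCCCCCC=C | intermediate
6 | 9-[(11S)-11-methoxydodecyl]-9-borabicyclo[3.3.1]nonane | CO[C@@H](C)CCCCCCCCCCB1C2CCCC1CCC2 | intermediate
7 | (S)-11-methoxydodecan-1-ol | CO[C@@H](C)CCCCCCCCCCO | intermediate
8 | (S)-11-methoxydodecanal | CO[C@@H](C)CCCCCCCCCC=O | intermediate
9 | methyl 2,4-dihydroxy-6-methylbenzoate | COC(=O)c1c(C)cc(O)cc1O | starting material
10 | methyl 2,4-bis(benzyloxy)-6-methylbenzoate | COC(=O)c1c(C)cc(OCc2ccccc2)cc1OCc1ccccc1 | intermediate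
11 | {[3,5-bis(benzyloxy)-2-(methoxycarbonyl)phenyl]methyl}lithium | [Li]Cc1cc(OCc2ccccc2)cc(OCc2ccccc2)c1C(=O)OC | intermediate
12 | [3,5-bis(benzyloxy)-2-(methoxycarbonyl)phenyl]acetic acid | COC(=O)c1c(CC(=O)O)cc(OCc2ccccc2)cc1OCc1ccccc1 | intermediate
13 | 2,4-bis(benzyloxy)-6-(carboxymethyl)benzoic acid | OC(=O)Cc1cc(OCc2ccccc2)cc(OCc2ccccc2)c1C(=O)O | intermediate
14 | 6,8-bis(benzyloxy)isochromane-1,3-dione | O=C1Cc2cc(OCc3ccccc3)cc(OCc3ccccc3)c2C(=O)O1 | intermediate
15 | (4S)-6,8-bis(benzyloxy)-4-[(1R,11S)-1-hydroxy-11-methoxydodecyl]isochromane-1,3-dione | CO[C@@H](C)CCCCCCCCC[C@@H](O)[C@@H]1c2cc(OCc3ccccc3)cc(OCc3ccccc3)c2C(=O)OC1=O | intermediate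
16 | (3R,4S)-6,8-bis(benzyloxy)-3-[(10S)-10-methoxyundecyl]-1-oxoisochromane-4-carboxylic acid | CO[C@@H](C)CCCCCCCCC[C@@H]1[C@@H](C(=O)O)c2cc(OCc3ccccc3)cc(OCc3ccccc3)c2C(=O)O1 | intermediate
17 | 2-thioxopyridin-1(2H)-yl (3R,4S)-6,8-bis(benzyloxy)-3-[(10S)-10-methoxyundecyl]-1-oxoisochromane-4-carboxylate | CO[C@@H](C)CCCCCCCCC[C@@H]1[C@@H](C(=O)On2ccccc2=S)c2cc(OCc3ccccc3)cc(OCc3ccccc3)c2C(=O)O1 | intermediate
18 | (3R)-6,8-bis(benzyloxy)-3-[(10S)-10-methoxyundecyl]isochroman-1-one | CO[C@@H](C)CCCCCCCCC[C@@H]1Cc2cc(OCc3ccccc3)cc(OCc3ccccc3)c2C(=O)O1 | intermediate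
19 | (3R)-6,8-dihydroxy-3-[(10S)-10-methoxyundecyl]isochroman-1-one | CO[C@@H](C)CCCCCCCCC[C@@H]1Cc2cc(O)cc(O)c2C(=O)O1 | target

**Step count and risks**
Total step count: 11. Longest linear sequence: 7 steps (steps 5–11; the branch through steps 1–4 and 9–11 is equally long).

Steps most likely to fail:

1. Step 9. The catalyst may discriminate poorly between the faces of an unbranched aliphatic aldehyde. In addition, retro-aldol equilibration before a slow lactonisation onto the electron-rich, ortho-alkoxy-shielded C1 carbonyl could erode the C3 configuration. The fallback sets the stereocentre after the ring closure instead of during it. It sets out from 14 (with 8): the same annulation is run without chiral control (iPr2NEt, CH2Cl2, rt) and should give 6,8-bis(benzyloxy)-3-[(10S)-10-methoxyundecyl]-1-oxoisochromane-4-carboxylic acid F1 as a mixture of C3/C4 isomers. Kochi oxidative decarboxylation (Pb(OAc)4, Cu(OAc)2 cat., pyridine, benzene, 80 °C) should then give the isocoumarin 6,8-bis(benzyloxy)-3-[(10S)-10-methoxyundecyl]-1H-isochromen-1-one F2. Asymmetric hydrogenation of its C3=C4 bond (Ru(cod)(2-methylallyl)2, a chiral N-heterocyclic carbene ligand generated from its imidazolinium tetrafluoroborate and KOtBu, H2 under pressure, hexane, rt; ligand enantiomer chosen for 3R) comes back to the route at 18.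

2. Step 10. The radical chain may stall because the stabilised benzylic C4 radical adds to the thiocarbonyl sulfur of a second thiohydroxamate molecule faster than it abstracts hydrogen from the thiol. Acyl activation of an acid that carries a β-acyloxy group also invites ring opening by β-elimination. The fallback removes the carboxyl group without any acyl activation. It sets out from 16 and comes back at 18 in one operation: hydrodecarboxylation of the free acid under acridinium photoredox catalysis (9-mesityl-10-methylacridinium tetrafluoroborate, (PhS)2, 2,6-lutidine, CF3CH2OH, blue light). The carboxylate is oxidised by electron transfer, loses CO2, and the C4 radical is reduced by the catalytic thiol. No new compound arises on the way (F0).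

3. Step 7. Hydroxide attack at a carbonyl carbon flanked by two ortho substituents is slow, so the hydrolysis may stall at the half ester or need conditions under which the arylacetic acid arm is lost by decarboxylation. The fallback changes the site of attack. It sets out from 12 and comes back at 13: nucleophilic dealkylation (LiI, pyridine, reflux; then HCl) cleaves the ester by SN2 attack of iodide at the unhindered O-methyl carbon instead of at the shielded carbonyl carbon. No new compound arises on the way (F0).

**Further compounds**
F1 | step 9 | 6,8-bis(benzyloxy)-3-[(10S)-10-methoxyundecyl]-1-oxoisochromane-4-carboxylic acid (mixture of C3/C4 isomers) | CO[C@@H](C)CCCCCCCCCC1C(C(=O)O)c2cc(OCc3ccccc3)cc(OCc3ccccc3)c2C(=O)O1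
F2 | step 9 | 6,8-bis(benzyloxy)-3-[(10S)-10-methoxyundecyl]-1H-isochromen-1-one | CO[C@@H](C)CCCCCCCCCC1=Cc2cc(OCc3ccccc3)cc(OCc3ccccc3)c2C(=O)O1
F0 | step 10 | none | none
F0 | step 7 | none | none
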